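The numbers in the tables come from a simulation for substances that don't exist.

| flask | Q | time |
|---|---|---|
| grey | 0.500 M |  |
| ochre | 0.750 M |  |
| green | 0.300 M | 10 min |

- grey run (time / min: [L] / M): 0.40: 9 × 10⁻⁴; 0.76: 0.0015; 1.4: 0.0028; 2.8: 0.0134; 5.3: 0.0596; 10: 0.2929
- ochre run (time / min: [L] / M): 0.40: 0.0024; 0.76: 9 × 10⁻⁴; 1.4: 0.0030; 2.8: 0.0187; 5.3: 0.0927; 10: 0.5224

(scatter of a reading: 0.002 M)

1. apparent order in [Q] of the starting rate, round the charge of the grey run (the rate where two percent of its Q have turned into L) (one fixed amount of L, the same in the runs compared)
2. L in the green run at 10 min, as a share of the Q charged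

- Overall: Q -> L.
- Constant volume, constant temperature.
- The analysis sees a species whether free or bound.
- An order is taken over about fifteen percent of the charge, up and down.

1. Read the last reading of each run as a share of its charge, the end share. Grey holds 0.2929 M of L at 10 min, which is 58.6% of its Q; ochre holds 0.5224 M at 10 min, which is 69.7% of its Q.

2. Turn the question round. If the end share stayed level as the charge changes, green would match grey, and grey and ochre would agree within a scatter of about 0.400% of the grey charge. But ochre stands 11 percentage points above grey, far outside that scatter.

3. Express that gap as a power. The logarithm of the share ratio over the logarithm of the charge ratio gives a reading of 0.427. This share slope, how steeply the end share follows the charge, is the apparent order of the end amount in the charge, less one. Level shares mean a slope of 0.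

4. Take grey as the large term and reckon green as a correction to it. The green charge is 0.600 of the grey charge, so, if the slope holds below grey, the grey share is multiplied by 0.804. This reckoning puts green at 47.1% at 10 min.

5. The forecast puts the order at 0.4 and green at 42%, lower than this reckoning: “Growth then slows”.

    Q → Z (0.2898 min⁻¹)
    Z → L (0.1380 min⁻¹)
    Q + L → 2 L (5.508 M⁻¹ min⁻¹)
    2 Q ⇌ Q2, settled at all times (48.10 M⁻¹)

6. Green holds 49.5% of its charge as L at 10 min, which is 2.4 points above this reckoning, and the apparent order of the starting rate round the grey charge is 0.40. L made reached half of the Q charged at 9.34 min in grey and at 8.67 min in ochre. Between green and grey the share slope comes to 0.329, flatter than the 0.427 between grey and ochre.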